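Amounts first, for whoever takes this bench: the flask holds 0.10 M of electrophile, 0.100 M of nucleophile and 0.150 M of free base, and you come at 3.0 h.

| flask | electrophile | nucleophile | free base | remark | time |
|---|---|---|---|---|---|
| east | 0.050 M | 0.10 M | 0.15 M | run made earlier |  |
| north | 0.20 M | 0.10 M | 0.15 M | run made earlier |  |
| north-east | 0.10 M | 0.10 M | 0.075 M | run made earlier |  |
| flask | 0.10 M | 0.100 M | 0.150 M |  | 3.0 h |

| run | time / h | electrophile / % | target / % |
|---|---|---|---|
| east | 0.417 | 72.7 | 26.8 |
| east | 0.833 | 55.3 | 44.4 |
| east | 1.33 | 41.8 | 58.6 |
| east | 1.50 | 37.8 | 62.1 |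
| east | 2.00 | 29.2 | 71.5 |
| east | 2.50 | 22.2 | 77.9 |
| north | 0.167 | 89.5 | 10.8 |
| north | 0.500 | 76.2 | 23.0 |
| north | 0.833 | 69.1 | 31.5 |
| north | 1.33 | 62.0 | 38.5 |
| north | 2.00 | 56.1 | 44.0 |
| north | 2.50 | 54.4 | 45.7 |
| north-east | 0.200 | 86.9 | 13.6 |
| north-east | 0.333 | 80.0 | 20.4 |
| north-east | 0.667 | 66.2 | 33.5 |
| north-east | 1.33 | 49.3 | 50.2 |
| north-east | 2.50 | 33.5 | 66.0 |

(each reading ± 0.3 percentage points)

- candidate steps: electrophile + nucleophile -> acid set free + target; nucleophile + acid set free <-> protonated nucleophile; acid set free + free base <-> salt of the base; acid set free -> by-product carried off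
- the earlier runs do not show how much of nucleophile is bound; that part of a forecast is a guess

* part of the electrophile that has reacted at 3.0 h
* share of the unused nucleophile that is free and not bound as protonated nucleophile, at 3.0 h

The north-east run started with the same electrophile and nucleophile charges, so I read its clock at 1.33 h:

half-life = time × [electrophile] / ([electrophile at start] − [electrophile]) = 1.29 h

This second-order half-life is the time in which equal charges fall to half. Unlike a first-order time constant it stretches, so the share left is the inverse of one plus the count of half-lives:

count = 2.32, reacted = 69.9%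

That run, charged with half of this free base, gives 1.26 h at its last reading, close to the first figure, so its clock held steady along that run; please add no free base, and do not top up either reactant, since this clock was read for these charges of electrophile and nucleophile. The forecast says 70% of the electrophile reacted (68% to 72%) and 97% of the unused nucleophile free (85% to 100%), adding of the second, “this is a guess, hence the wider range”.

    electrophile + nucleophile → acid set free + target (k = 0.00234 /M/s)
    nucleophile + acid set free ⇌ protonated nucleophile, settled at all times (K = 110 /M)
    acid set free + free base ⇌ salt of the base (K = 10.0 /M, k = 0.118 /M/s)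
    acid set free → by-product carried off (k = 0.0103 /s)

The flask gives 70.3% of the electrophile reacted and 97.7% of the unused nucleophile free. At 3.00 h its free base stands at 99.8% of charge, with 0.0691 M of by-product carried off, more than the 3.29 × 10⁻⁴ M of salt of the base. For a neighbour charged like this flask but with 0.060 M of electrophile, the count is scaled by the gap between charges over 0.10 M:

x = 0.928, left = gap / ([nucleophile at start] e^x − [electrophile at start]) = 20.7%

That neighbour has 19.7% of its electrophile left.

The data were computed with made-up constants, and the scatter is random.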